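in all of them: gas 0.077 mM (held)

|  | solid substrate | remark | time |
|---|---|---|---|
| north | 3.000 × 10⁻⁵ M | run made earlier |  |
| west | 1.6 × 10⁻⁴ M | run made earlier |  |
| Monday's | 4.0 × 10⁻⁵ M |  | 15 min |
| Wednesday's | 6.0 × 10⁻⁵ M |  | 15 min |
| Thursday's | 8.0 × 10⁻⁵ M |  | 15 min |
| Sunday's | 1.2 × 10⁻⁴ M |  | 15 min |
| Tuesday's | 2.0 × 10⁻⁴ M |  | 15 min |

| run | time / min | target / % | solid substrate / % |
|---|---|---|---|
| north | 1.00 | 60 | 3 |
| north | 2.50 | 87 | 0 |
| north | 5.00 | 84 | 2 |
| north | 8.00 | 88 | 0 |
| north | 10.0 | 86 | 1 |
| west | 2.00 | 25 | 8 |
| west | 4.00 | 37 | 3 |
| west | 6.00 | 38 | 1 |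
| west | 8.00 | 39 | 0 |
| west | 10.0 | 38 | 0 |

(standard deviation of a reading: 1.5 percentage points)

- at the start none of the solid substrate is in solution
- at the start none of the gas is in solution
- a step back or a flat step of under half a percent of the largest counts as no turn
- a reading or a percentage of target counts all its forms, free or not
- the concentration of target that is asked is that of its free form alone
- "hardly changes" means that all values lie within two and a half points (for a concentration: within two and a half percent of the largest)
- a step back or a flat step of under half a percent of the largest counts as no turn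

- [target] (only what is free in solution) at the end for Monday's, Wednesday's, Thursday's, Sunday's, Tuesday's, in this order
- how that number moves from the first to the last of them (rises all the way / rises, then falls / falls all the way / hardly changes / falls, then rises)

1. Solid substrate leaves these flasks by two roads: one gives target, the other loses it. Target first appears at 1.80 × 10⁻⁵ M min⁻¹ in the north run and 2.00 × 10⁻⁵ M min⁻¹ in the west run, so I treat the road to target as a steady feed of like size at both charges.

2. I assume that the loss grows with the square of [solid substrate]. The north plateau holds 86.2 % of the charge as target, so it loses 13.8 %.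

3. Now I replace the curve by its mean. If [solid substrate] falls in a nearly straight line, its mean square is a third of the starting square. The lost share is then a third of the squared ratio of charge to crossover charge. This gives a crossover charge of 4.67 × 10⁻⁵ M, the [solid substrate] at which loss equals feed.

4. At a given charge, a further bit of solid substrate yields target in the share one over one plus the squared ratio of charge to crossover charge. This is the marginal yield, or differential selectivity. It falls from 7.85 % at the west charge to 5.17 % at Tuesday's charge.

5. The west plateau holds 6.08 × 10⁻⁵ M of target. The west plateau readings spread from 37 % to 39 %, so I widen by half that spread. Adding Tuesday's extra charge at the higher share, plus the widening, gives an upper estimate of 6.55 × 10⁻⁵ M. Adding it at the lower share, minus the widening, gives a lower estimate of 6.13 × 10⁻⁵ M. These are estimates from a rough model, not strict bounds. Both count every form of target, so free target can stand lower. The marginal yield stays above zero, so I expect counted target to keep rising with charge.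

6. The forecast gives 3.200 × 10⁻⁵ M, 4.250 × 10⁻⁵ M, 5.000 × 10⁻⁵ M, 5.800 × 10⁻⁵ M and 6.300 × 10⁻⁵ M, rises all the way, and says “I therefore interpolated empirically”; its last value stands inside my bracket.

7. The flasks give 3.30 × 10⁻⁵ M, 4.28 × 10⁻⁵ M, 4.94 × 10⁻⁵ M, 5.40 × 10⁻⁵ M and 5.40 × 10⁻⁵ M: rises all the way.

    solid substrate ⇌ dissolved substrate, rate k1*(cs1 - [dissolved substrate]) while solid is left; crystals form when [dissolved substrate] > cs1 (solubility = 0.0250 mM, k = 0.0237 s⁻¹)
    dissolved substrate + partner → target (k = 863 M⁻¹ s⁻¹)
    2 dissolved substrate → side product (k = 123 M⁻¹ s⁻¹)
    solid product ⇌ target, rate k4*(cs4 - [target]) while solid is left; crystals form when [target] > cs4 (solubility = 0.0540 mM, k = 1.77 s⁻¹)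
    gas ⇌ partner, rate k5*(csat - [partner]) (kL = 0.0439 s⁻¹)
    2 solid substrate → homo dimer (k = 85.5 M⁻¹ s⁻¹)

Tuesday's flask ends with 6.46 × 10⁻⁵ M of target counted, of which solid product holds 1.06 × 10⁻⁵ M, and free target reads 5.40 × 10⁻⁵ M against a saturation value of 0.054 mM. At the start of Tuesday's flask, homo dimer takes solid substrate at 4.10 × 10⁻⁴ M min⁻¹, ten times the 3.56 × 10⁻⁵ M min⁻¹ of dissolving. From Sunday's flask to Tuesday's, the extra charge returns 9.02 % as counted target, between the marginal yields of 13.2 % at Sunday's charge and 5.17 % at Tuesday's.

The earlier runs and the new flask were computed with constants of no real substance; noise was put on by code.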